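**Retrosynthetic overview**

1. Feature: in the oxolan-2-one ring of the target (O1, C2=O, C3, C4, C5) the C3–C4 bond joins the arylidene-bearing C3 to the only stereocentre, C4 (S). The exocyclic C3=CH–Ar alkene holds its aryl cis to the C2 carbonyl (Z).
2. Target 12 ⇐ tris-silyl ether 11, by cleaving three ArO–Si bonds in the last step.
3. 11 ⇐ (Z)-cinnamyl arylpropiolate 10, by disconnecting C3–C4: Rh/H2 reductive 1,6-enyne cyclisation. The lactone is the only ring formed, and it forms here.
4. 10 ⇐ arylpropiolic acid 9 + (Z)-allylic alcohol 4 (ester C–O bond).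
5. 9 ⇐ 3,4-dihydroxy-5-methoxybenzaldehyde 5 (silylation, Corey–Fuchs, CO2); 4 ⇐ vanillin 1 (silylation, Still–Gennari, DIBAL-H).

Key step: step 8

Assumption 1: the cinnamyl alkene is used as the Z isomer, because oxidative cyclisation of allyl alkynoates on cationic rhodium–bisphosphine is established for cis-1,2-disubstituted alkenes and trans alkenes are expected to cyclise reluctantly. The benzylic carbon ends as CH2, so the alkene geometry does not appear in the product.

Assumption 2: the sense of induction is to be assigned on the first run; (S)-BINAP is written, and (R)-BINAP is taken instead if C4 should come out R.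

Assumption 3: the phenols are carried as TBS ethers, so that the last step needs neither strong acid nor free phenoxide.

**Route**

Step 1
Reactants: 1 vanillin
Product: 2 4-(tert-butyldimethylsilyloxy)-3-methoxybenzaldehyde
Conditions: TBSCl, imidazole, DMF, rt
Reagents that add atoms: tert-butyldimethylsilyl chloride (TBSCl), CC(C)(C)[Si](C)(C)Cl
Why: Imidazole-promoted O-silylation of the phenol is fast and leaves the aldehyde untouched; the silyl ether masks the acidic OH for the olefination, the hydride reduction and the Rh step.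

Step 2
Reactants: 2 4-(tert-butyldimethylsilyloxy)-3-methoxybenzaldehyde
Product: 3 methyl (2Z)-3-[4-(tert-butyldimethylsilyloxy)-3-methoxyphenyl]prop-2-enoate
Conditions: (CF3CH2O)2P(O)CH2CO2Me, KN(SiMe3)2, 18-crown-6, THF, −78 °C
Reagents that add atoms: methyl 2-[bis(2,2,2-trifluoroethoxy)phosphoryl]acetate, COC(=O)CP(=O)(OCC(F)(F)F)OCC(F)(F)F
Why: Still–Gennari variant of the Horner–Wadsworth–Emmons olefination: with the trifluoroethyl phosphonate and a crown-ether-separated potassium enolate the syn oxaphosphetane should collapse faster than it equilibrates, which gives the (Z)-cinnamate from an aromatic aldehyde while the aryl silyl ether survives the short exposure to base at −78 °C.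

Step 3
Reactants: 3 methyl (2Z)-3-[4-(tert-butyldimethylsilyloxy)-3-methoxyphenyl]prop-2-enoate
Product: 4 (2Z)-3-[4-(tert-butyldimethylsilyloxy)-3-methoxyphenyl]prop-2-en-1-ol
Conditions: i-Bu2AlH (DIBAL-H), CH2Cl2, −78 °C; aq. potassium sodium tartrate
Reagents that add atoms: none
Why: 1,2-Reduction of the enoate by DIBAL-H at low temperature should give the allylic alcohol with the Z alkene and the aryl silyl ether intact, and the neutral tartrate work-up avoids acid that would ionise or isomerise the electron-rich cinnamyl alcohol.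

Step 4
Reactants: 5 3,4-dihydroxy-5-methoxybenzaldehyde
Product: 6 3,4-bis(tert-butyldimethylsilyloxy)-5-methoxybenzaldehyde
Conditions: TBSCl (excess), imidazole, DMAP (cat.), DMF, rt to 40 °C
Reagents that add atoms: tert-butyldimethylsilyl chloride (TBSCl), CC(C)(C)[Si](C)(C)Cl
Why: Double O-silylation; the 4-OH flanked by OSi and OMe is hindered but should still silylate under imidazole/DMAP catalysis in DMF as 2,6-disubstituted phenols do, and both acidic OH groups must be masked before n-BuLi is used.

Step 5
Reactants: 6 3,4-bis(tert-butyldimethylsilyloxy)-5-methoxybenzaldehyde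
Product: 7 5-(2,2-dibromoethenyl)-1,2-bis(tert-butyldimethylsilyloxy)-3-methoxybenzene
Conditions: CBr4, PPh3, Zn, CH2Cl2, 0 °C to rt
Reagents that add atoms: carbon tetrabromide, BrC(Br)(Br)Br
Why: Ramirez dibromo-olefination (first stage of the Corey–Fuchs sequence): the ylide Ph3P=CBr2 made from CBr4, PPh3 and Zn undergoes a Wittig reaction with the aldehyde, and the Zn variant avoids Ph3PBr2 so that the silyl ethers stay in place.

Step 6
Reactants: 7 5-(2,2-dibromoethenyl)-1,2-bis(tert-butyldimethylsilyloxy)-3-methoxybenzene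
Product: 9 3-[3,4-bis(tert-butyldimethylsilyloxy)-5-methoxyphenyl]prop-2-ynoic acid, via lithium arylacetylide 8 (not isolated)
Conditions: n-BuLi (2.1 equiv), THF, −78 °C; CO2; then cold 1 M HCl
Reagents that add atoms: carbon dioxide, O=C=O
Why: Second stage of the Corey–Fuchs sequence: bromine–lithium exchange, elimination and deprotonation give the lithium acetylide, whose carboxylation by CO2 is a standard route to arylpropiolic acids, and aryl silyl ethers tolerate n-BuLi at −78 °C.

Step 7
Reactants: 9 3-[3,4-bis(tert-butyldimethylsilyloxy)-5-methoxyphenyl]prop-2-ynoic acid; 4 (2Z)-3-[4-(tert-butyldimethylsilyloxy)-3-methoxyphenyl]prop-2-en-1-ol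
Product: 10 (2Z)-3-[4-(tert-butyldimethylsilyloxy)-3-methoxyphenyl]prop-2-en-1-yl 3-[3,4-bis(tert-butyldimethylsilyloxy)-5-methoxyphenyl]prop-2-ynoate
Conditions: DCC, DMAP (cat.), CH2Cl2, 0 °C
Reagents that add atoms: none
Why: Steglich esterification: the activated acid (O-acylisourea, then acylpyridinium) acylates the unhindered primary allylic alcohol at 0 °C under neutral conditions, which should keep the Z alkene, the ynoate and the silyl ethers unchanged.

Step 8
Reactants: 10 (2Z)-3-[4-(tert-butyldimethylsilyloxy)-3-methoxyphenyl]prop-2-en-1-yl 3-[3,4-bis(tert-butyldimethylsilyloxy)-5-methoxyphenyl]prop-2-ynoate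
Product: 11 (3Z,4S)-3-{[3,4-bis(tert-butyldimethylsilyloxy)-5-methoxyphenyl]methylidene}-4-{[4-(tert-butyldimethylsilyloxy)-3-methoxyphenyl]methyl}oxolan-2-one
Conditions: [Rh(cod)2]OTf (10 mol%), (S)-BINAP (10 mol%), H2 (1 atm), ClCH2CH2Cl, 25 °C
Reagents that add atoms: none
Why: Proposed new method: the cationic monovalent rhodium–BINAP fragment binds the alkyne and the alkene of 10 and undergoes oxidative cyclisation to a trivalent rhodacyclopentene, in which the new C3–C4 bond closes the lactone with both unsaturations outside the new ring (5-exo closure); hydrogen then cleaves the vinyl C–Rh and the benzylic C–Rh bonds (H2 activation followed by two C–H reductive eliminations) and returns the catalyst. The closest known reaction types are the hydrogen-mediated enantioselective reductive cyclisation of 1,6-enynes bearing monosubstituted alkenes on this catalyst and the rhodium–BINAP Alder-ene cycloisomerisation of (Z)-allyl arylpropiolates to α-arylidene-γ-butyrolactones, which shows the oxidative cyclisation for ester-tethered aryl ynoates with cis-1,2-disubstituted alkenes; new here is the hydrogenolytic exit on a styrenyl alkene. The C4 stereocentre is set in the oxidative cyclisation, where the C2-symmetric bisphosphine selects the alkene face (catalyst control, no other stereocentre is present). The Z geometry follows because Rh and C4 are cis on the metallacycle double bond, so the hydrogen that replaces Rh ends cis to C4 and the aryl cis to the C2 carbonyl. Chemoselectivity over plain hydrogenation should hold because C–C bond formation precedes H2 activation on this catalyst and the electron-poor ynoate cyclises readily, and the Alder-ene exit is closed because the Rh-bearing benzylic carbon has no eliminable hydrogen outside the metallacycle. Regioselectivity (ynoate α-carbon to the internal alkene carbon) is fixed by the five-membered tether and by the benzyl-stabilised C–Rh bond.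

Step 9
Reactants: 11 (3Z,4S)-3-{[3,4-bis(tert-butyldimethylsilyloxy)-5-methoxyphenyl]methylidene}-4-{[4-(tert-butyldimethylsilyloxy)-3-methoxyphenyl]methyl}oxolan-2-one
Product: 12 (3Z,4S)-3-[(3,4-dihydroxy-5-methoxyphenyl)methylidene]-4-[(4-hydroxy-3-methoxyphenyl)methyl]oxolan-2-one
Conditions: Bu4NF, AcOH, THF, 0 °C
Reagents that add atoms: none
Why: Fluoride cleaves the three aryl Si–O bonds (strong Si–F bond), and the acetic acid buffer protonates each phenoxide as it forms, so that no vinylogous enolate arises that could isomerise the Z arylidene or move the alkene into the ring; the lactone and C4 should be untouched at 0 °C.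

**Compound list**

1 | vanillin (4-hydroxy-3-methoxybenzaldehyde) | COc1cc(C=O)ccc1O | starting material
2 | 4-(tert-butyldimethylsilyloxy)-3-methoxybenzaldehyde | COc1cc(C=O)ccc1O[Si](C)(C)C(C)(C)C | intermediate
3 | methyl (2Z)-3-[4-(tert-butyldimethylsilyloxy)-3-methoxyphenyl]prop-2-enoate | COC(=O)/C=C\c1ccc(O[Si](C)(C)C(C)(C)C)c(OC)c1 | intermediate
4 | (2Z)-3-[4-(tert-butyldimethylsilyloxy)-3-methoxyphenyl]prop-2-en-1-ol | OC/C=C\c1ccc(O[Si](C)(C)C(C)(C)C)c(OC)c1 | intermediate
5 | 3,4-dihydroxy-5-methoxybenzaldehyde | COc1cc(C=O)cc(O)c1O | starting material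
6 | 3,4-bis(tert-butyldimethylsilyloxy)-5-methoxybenzaldehyde | COc1cc(C=O)cc(O[Si](C)(C)C(C)(C)C)c1O[Si](C)(C)C(C)(C)C | intermediate
7 | 5-(2,2-dibromoethenyl)-1,2-bis(tert-butyldimethylsilyloxy)-3-methoxybenzene | COc1cc(C=C(Br)Br)cc(O[Si](C)(C)C(C)(C)C)c1O[Si](C)(C)C(C)(C)C | intermediate
8 | lithium [3,4-bis(tert-butyldimethylsilyloxy)-5-methoxyphenyl]acetylide | [Li]C#Cc1cc(OC)c(O[Si](C)(C)C(C)(C)C)c(O[Si](C)(C)C(C)(C)C)c1 | intermediate
9 | 3-[3,4-bis(tert-butyldimethylsilyloxy)-5-methoxyphenyl]prop-2-ynoic acid | OC(=O)C#Cc1cc(OC)c(O[Si](C)(C)C(C)(C)C)c(O[Si](C)(C)C(C)(C)C)c1 | intermediate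
10 | (2Z)-3-[4-(tert-butyldimethylsilyloxy)-3-methoxyphenyl]prop-2-en-1-yl 3-[3,4-bis(tert-butyldimethylsilyloxy)-5-methoxyphenyl]prop-2-ynoate | COc1cc(/C=C\COC(=O)C#Cc2cc(O[Si](C)(C)C(C)(C)C)c(O[Si](C)(C)C(C)(C)C)c(OC)c2)ccc1O[Si](C)(C)C(C)(C)C | intermediate
11 | (3Z,4S)-3-{[3,4-bis(tert-butyldimethylsilyloxy)-5-methoxyphenyl]methylidene}-4-{[4-(tert-butyldimethylsilyloxy)-3-methoxyphenyl]methyl}oxolan-2-one | COc1cc(C[C@@H]2COC(=O)/C2=C\c2cc(O[Si](C)(C)C(C)(C)C)c(O[Si](C)(C)C(C)(C)C)c(OC)c2)ccc1O[Si](C)(C)C(C)(C)C | intermediate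
12 | (3Z,4S)-3-[(3,4-dihydroxy-5-methoxyphenyl)methylidene]-4-[(4-hydroxy-3-methoxyphenyl)methyl]oxolan-2-one | COc1cc(C[C@@H]2COC(=O)/C2=C\c2cc(O)c(O)c(OC)c2)ccc1O | target

**Totals**

Total step count: 9. Longest linear sequence: 6 steps (steps 4 to 9, from 5).

**Steps most likely to fail**

Step 8. The oxidative cyclisation of the 1,2-disubstituted styrenyl alkene may be slow, so that plain hydrogenation of the alkyne or alkene, Z-to-E isomerisation of the cinnamyl alkene by a rhodium hydride, ionisation of the allylic C–O bond, poor facial selectivity or over-reduction of the arylidene take over. The fallback uses known chemistry, sets out from acid 9 and returns at 11.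
- Steglich esterification of 9 with an excess of (Z)-but-2-ene-1,4-diol should give (2Z)-4-hydroxybut-2-en-1-yl 3-[3,4-bis(tert-butyldimethylsilyloxy)-5-methoxyphenyl]prop-2-ynoate F1.
- Without hydrogen, cationic monovalent rhodium–BINAP ([Rh(cod)Cl]2, BINAP, AgSbF6, ClCH2CH2Cl, rt) should effect the enantioselective Alder-ene cycloisomerisation known for (Z)-allyl alkynoates. After the same oxidative cyclisation, β-hydride elimination from the CH2OH carbon and C–H reductive elimination give an enol that tautomerises to [(3S,4Z)-4-{[3,4-bis(tert-butyldimethylsilyloxy)-5-methoxyphenyl]methylidene}-5-oxooxolan-3-yl]acetaldehyde F2, with the Z arylidene and the ring stereocentre already set.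
- Pinnick oxidation (NaClO2, NaH2PO4, 2-methylbut-2-ene, t-BuOH/H2O) should give [(3S,4Z)-4-{[3,4-bis(tert-butyldimethylsilyloxy)-5-methoxyphenyl]methylidene}-5-oxooxolan-3-yl]acetic acid F3.
- N-Hydroxyphthalimide and N,N'-diisopropylcarbodiimide should convert it into the 1,3-dioxoisoindolin-2-yl ester F4.
- Nickel-catalysed decarboxylative cross-electrophile coupling of F4 (NiBr2·glyme, 4,4'-di-tert-butyl-2,2'-bipyridine, Zn, DMA, rt) with tert-butyl(4-iodo-2-methoxyphenoxy)dimethylsilane F5 (from 4-iodo-2-methoxyphenol, TBSCl, imidazole) should replace CO2 by the aryl group and give 11. The primary radical sits one carbon away from the stereocentre, which is therefore not touched.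

Step 9. Fluoride treatment may cause Z-to-E isomerisation of the arylidene through a transient para-phenoxide (vinylogous enolate). The fallback sets out from 11 and returns at 12. The desilylation is run as before and the isomer mixture is accepted. The separated (3E,4S)-3-[(3,4-dihydroxy-5-methoxyphenyl)methylidene]-4-[(4-hydroxy-3-methoxyphenyl)methyl]oxolan-2-one F6 is irradiated (about 350 nm, degassed MeCN) to a photostationary E/Z mixture, from which 12 is separated and F6 recycled. The geometry is then set by photo-equilibration, which does not touch C4.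

Step 7. The activated arylpropiolic acid may condense with itself (anhydride, then dehydro-Diels–Alder), DMAP may add to the ynoate, and the Z allylic alcohol may ionise or isomerise. The fallback sets out from dibromoalkene 7 and alcohol 4 and returns at 10, forming the C(sp)–C(=O) bond instead of the ester C–O bond. Alcohol 4 and 1,1'-carbonyldiimidazole (CH2Cl2, rt) should give (2Z)-3-[4-(tert-butyldimethylsilyloxy)-3-methoxyphenyl]prop-2-en-1-yl 1H-imidazole-1-carboxylate F7. Lithium acetylide 8, made from 7 with n-BuLi as in step 6, is then acylated with F7 at −78 °C (THF) to give 10, so that no free or activated propiolic acid is present.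

**Further compounds**

F1 | step 8 | (2Z)-4-hydroxybut-2-en-1-yl 3-[3,4-bis(tert-butyldimethylsilyloxy)-5-methoxyphenyl]prop-2-ynoate | OC/C=C\COC(=O)C#Cc1cc(OC)c(O[Si](C)(C)C(C)(C)C)c(O[Si](C)(C)C(C)(C)C)c1
F2 | step 8 | [(3S,4Z)-4-{[3,4-bis(tert-butyldimethylsilyloxy)-5-methoxyphenyl]methylidene}-5-oxooxolan-3-yl]acetaldehyde | O=CC[C@@H]1COC(=O)/C1=C\c2cc(OC)c(O[Si](C)(C)C(C)(C)C)c(O[Si](C)(C)C(C)(C)C)c2
F3 | step 8 | [(3S,4Z)-4-{[3,4-bis(tert-butyldimethylsilyloxy)-5-methoxyphenyl]methylidene}-5-oxooxolan-3-yl]acetic acid | OC(=O)C[C@@H]1COC(=O)/C1=C\c2cc(OC)c(O[Si](C)(C)C(C)(C)C)c(O[Si](C)(C)C(C)(C)C)c2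
F4 | step 8 | 1,3-dioxoisoindolin-2-yl [(3S,4Z)-4-{[3,4-bis(tert-butyldimethylsilyloxy)-5-methoxyphenyl]methylidene}-5-oxooxolan-3-yl]acetate | O=C(C[C@@H]1COC(=O)/C1=C\c2cc(OC)c(O[Si](C)(C)C(C)(C)C)c(O[Si](C)(C)C(C)(C)C)c2)ON3C(=O)c4ccccc4C3=O
F5 | step 8 | tert-butyl(4-iodo-2-methoxyphenoxy)dimethylsilane | COc1cc(I)ccc1O[Si](C)(C)C(C)(C)C
F6 | step 9 | (3E,4S)-3-[(3,4-dihydroxy-5-methoxyphenyl)methylidene]-4-[(4-hydroxy-3-methoxyphenyl)methyl]oxolan-2-one | COc1cc(C[C@@H]2COC(=O)/C2=C/c2cc(O)c(O)c(OC)c2)ccc1O
F7 | step 7 | (2Z)-3-[4-(tert-butyldimethylsilyloxy)-3-methoxyphenyl]prop-2-en-1-yl 1H-imidazole-1-carboxylate | O=C(OC/C=C\c1ccc(O[Si](C)(C)C(C)(C)C)c(OC)c1)n1ccnc1
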